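The closed, stirred vessel starts with none of the solid substrate in solution, so I watched what left the solid and how little of it reached the target.

the same everywhere: solid substrate 20 mM

| run | coupling partner | second substrate | protic impurity | remark | time |
|---|---|---|---|---|---|
| birch | 12 mM | 10 mM | 2 mM | run made earlier |  |
| flask | 12.0 mM | 20.0 mM | 2.00 mM |  | 40 min |

birch run (percent of the solid substrate charged)

| time / min | solid substrate / % | target / % |
|---|---|---|
| 0.333 | 97.1 | 0 |
| 0.500 | 97.7 | 0 |
| 0.667 | 95.6 | 1.3 |
| 1.00 | 92.2 | 2.7 |
| 1.50 | 91.4 | 0.6 |
| 2.50 | 91.3 | 2.6 |
| 4.00 | 87.7 | 3.5 |

(each reading ± 1 percentage point)

- given per volume of solution although it is solid: solid substrate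
- at the start none of the solid substrate is in solution
- what has only dissolved of solid substrate counts as not reacted
- what has gone from starting material into another species counts as reacted, even if it can come back

- part of the solid substrate that has turned into other species by 40 min (what has only dissolved does not count)
- target at 40 min, in percent of the solid substrate charged

In the birch run, between 1.00 min and 4.00 min, the solid substrate fell by 4.5 percentage points while the target rose by 0.8 points, so the loss outran the target. At the last birch reading 8.80 % of the charge was neither solid nor target, though that figure also holds whatever had merely dissolved.

I took part of that loss for a quench, with the protic impurity as its limiting reagent, and carried the quench share, 10.0 %: charged [protic impurity] over charged [solid substrate], the part of the solid substrate it can take if one takes one. My first chain ran the target slope forward: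

target at the asked time: 13.1 %

conversion, quench share plus target: 23.1 %

The birch slope was the weak link, since its rise lay below the scatter of 1 point. I replaced it with the mean of the last 4 birch target readings, as my estimate of a flat target:

target: 2.35 %

conversion: 12.3 %

This flask holds twice the birch second substrate, and with no reading on that I left it out of my reckoning.

The forecast stood higher than my reckoning, at 33 % conversion and 20 % target, reading the early loss as “a fast stoichiometric quench”.

The flask gave 16.0 % conversion and 1.72 % target.

    starting material + coupling partner ⇌ target (K = 49.0 L mol⁻¹, k = 2.50 L mol⁻¹ s⁻¹)
    second substrate + coupling partner ⇌ second product (K = 32.0 L mol⁻¹, k = 7.70 L mol⁻¹ s⁻¹)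
    solid substrate ⇌ starting material, rate k3*(cs3 - [starting material]) while solid is left; crystals form when [starting material] > cs3 (solubility = 0.910 mM, k = 0.0330 s⁻¹)
    starting material + protic impurity → quenched substrate (k = 3.50 L mol⁻¹ s⁻¹)
    starting material ⇌ dormant form (K = 0.940, k = 0.0710 s⁻¹)

At 40.0 min this flask held 9.99 % quenched substrate against the quench share of 10.0 %, with protic impurity down to 0.0740 % of its charge. Beside it stood 4.28 % dormant form, which my conversion had not counted. A neighbouring flask with 8.0 mM of solid substrate had a quench share of 25.0 %. At 40.0 min it held 25.0 % quenched substrate, with 4.29 % target and 40.0 % conversion.

The numbers in the tables were generated by integration with made-up constants.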